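## The problem

Target 17 is a (2S)-flavan: ring A is the benzo ring C4a–C8a, ring C the dihydropyran, ring B the C2-phenyl. Its C8 is bonded to C2' of a 6'-hydroxy-4'-methoxy-5'-methylbenzofuran (furan ring E, benzo ring D). The C8–C2' bond joins an arene carbon flanked by two oxygens (O1 and 7-OH) to a furan carbon, so a late coupling there is hindered, electron-rich on both sides, and must also tell C8 from C6. Both benzene rings are phloroglucinol ethers whose three oxygens have different fates: O1 (ring C), 5-OMe and 7-OH on ring A; O1' (ring E), 4'-OMe and 6'-OH on ring D, with the 5'-methyl between the last two. C2 is the only stereocenter and is remote from every other functional group, so it must be set by a reagent; as a benzylic aryl ether it must then be kept from strong Lewis acids. The free phenols are easily oxidised and the furan C2'=C3' bond is reducible, so oxidation belongs to a stage where the phenols are masked or chelated, and hydrogenation to a stage before ring E exists. The enabling feature is the environment of C2': it carries C8 of ring A and, through C3', C3a' of ring D, and each of these aryl carbons has an ortho oxygen (C7–OH and C7a'–O1'). Adding water across C2'–O1' therefore gives a deoxybenzoin ArA–C(=O)–CH2–ArD with an ortho hydroxyl on either side, that is, a 2'-oxygenated isoflavone that has lost its O–CH= carbon. In addition, C8–C2'–C3' is the acetyl group of an acylphloroglucinol ring (O1, C8, O7, with 5-OMe opposite) that is mirror-symmetric before ring C is attached.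

## Retrosynthesis

**17 ⇒ 16 ⇒ 15.** The O1'–C2' bond of ring E is cut by retro-dehydration to give triol ketone 16, and the two ring D hydroxyls are masked as benzyl ethers in 15. Unlike a cut at C8–C2', this leaves the carbonyl carbon already on C8 and removes the heteroaromatic ring. The forward closure has no choice to make: only the C6-OH of the ring D benzyl unit is ortho to the CH2 (the other ortho position is OMe), and the ring A phenol cannot reach its own ketone.

**15 ⇒ 14.** One carbon is put back: 15 is what hydroxide leaves when it excises the O–CH= carbon of isoflavone 14 as formate. Compound 14 has one more ring but is the direct product of the aryl shift below, and its pyranone holds the ring A phenol during the oxidation. The forward step is the classical alkaline ring-opening and deformylation of an isoflavone.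

**14 ⇒ 12 (key).** The bond between the carbon alpha to the ketone and ring D (C3'–C3a' of 17) is cut by a retro-1,2-aryl shift, which returns ring D to the neighbouring carbon and gives chalcone 12. A direct alpha-arylation of the ketone would be an intermolecular coupling of two doubly ortho-substituted partners and would need a ring D halide of defined position. The shift is intramolecular, and the ring D carbon that migrates is the one that carried the formyl group. This follows the logic of isoflavonoid biogenesis (aryl shift, then loss of the one-carbon unit), used here as a synthetic device, without any claim that the plant makes 17 this way. Chalcone 12 is one aldol step from two small fragments.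

**12 ⇒ 11 + 5.** The enone C=C is cut by a Claisen–Schmidt disconnection into methyl ketone 11 (rings A, B, C with the stereocenter) and aldehyde 5 (ring D). The forward reaction must condense a hindered methyl ketone with a hindered aldehyde that cannot enolise.

**11 ⇒ 10 ⇒ 9.** The O1–C2 bond is cut (Mitsunobu closure with inversion) to give (R)-carbinol 10, and the carbinol is taken back to diketone 9 (asymmetric transfer hydrogenation). The stereocenter comes from the catalyst, and only the phenol beside the chain can become O1.

**9 ⇒ 6 + 7 (through 8).** The ring A–CH2 bond (C4a–C4) is cut as a conjugate addition of commercial 1-(2,6-dihydroxy-4-methoxyphenyl)ethanone 6 to phenyl vinyl ketone 8, made in the flask from 7. Compound 6 already contains the C8–C2' bond and both carbons of the furan. Its mirror symmetry makes the two ring CH positions equivalent, so the C6/C8 question never arises.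

**5 ⇒ 4 ⇒ 3 ⇒ 1.** The O-methyl, the two O-benzyl and the C-formyl bonds of ring D are cut back to mirror-symmetric 2-methylphloroglucinol 1. Formylation of 1 can give only one aldehyde 3. In 3 the three hydroxyls differ by their neighbours: one is para to CHO, one is ortho and flanked by H, and one is ortho and flanked by methyl. The last is the least reactive and is the one that must carry the methyl ether.

## Roads not taken

**Alternative 1:** Cut C8–C2' and join the finished halves by a Suzuki–Miyaura coupling of 8-bromoflavan A1 with benzofuran-2-ylboronate A2 (or the Sonogashira/cycloisomerisation variant), then debenzylate. This is the route most would draw first. It needs a bromination of the flavan that distinguishes C8 from C6, both of which lie between two oxygens. It couples a doubly ortho-substituted bromide with a 2-heteroarylboron reagent that is prone to protodeboronation. It also requires a separate benzofuran synthesis from the same differentiated ring D aldehyde plus a C2 unit and a borylation. The chosen plan never makes the hindered bond and needs no ring E building block.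

**Alternative 2:** Cut C2'=C3' and C2'–O1' and close ring E by an intramolecular Wittig reaction of the ester formed from flavan-8-carboxylic acid A3 and phosphonium salt A4. The acid again needs C8-selective functionalisation of the flavan and an oxidation. The ester must be made from a doubly ortho-substituted acid chloride, and the ylide must attack that hindered ester carbonyl. Ring D needs two different protecting groups and a redox change (CHO to CH2OH to CH2P). The chosen plan uses the ring D aldehyde as it is and gets the acyl carbon on C8 from 6.

**Alternative 3:** Cut C3'–C3a' directly by a palladium-catalysed alpha-arylation of ketone 11, as its methoxymethyl ether A6, with aryl bromide A5, then deprotect and cyclodehydrate. This reaches the carbon skeleton of 15 in one bond-forming step. However, A5 needs a bromination of a ring D ether at the position between OMe and OBn, and the position between the two OBn groups is not intrinsically disfavoured. Both coupling partners are doubly ortho-substituted, and the chelated phenol must be protected and freed. In the chosen plan the formyl group of 5 marks the ring D position, brings ring D in by an aldol reaction, and the C–C bond is then made by an intramolecular migration that is little affected by crowding.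

Key step: step 8

Assumption: 2-methylphloroglucinol 1, ketone 6 and chloroketone 7 are taken to be commercial, and the configuration at C2 is read from the SMILES as S.

## Route

Step 1
Reactants: 1 2-methylbenzene-1,3,5-triol
Product: 3 2,4,6-trihydroxy-3-methylbenzaldehyde, via aryl iminium chloride 2 (not isolated)
Conditions: POCl3 (1.2 equiv), DMF (1.5 equiv), EtOAc, 0 °C to rt; then H2O, 60 °C
Reagents that add atoms: N,N-dimethylformamide, CN(C)C=O (formyl carbon); water, O (formyl oxygen)
Why: Vilsmeier–Haack formylation of a phloroglucinol; the mirror plane of 1 makes its two ring CH positions equivalent, so only one aldehyde can form, and iminium salt 2 (and any aryl formate) is hydrolysed on work-up.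

Step 2
Reactants: 3 2,4,6-trihydroxy-3-methylbenzaldehyde
Product: 4 4,6-bis(benzyloxy)-2-hydroxy-3-methylbenzaldehyde
Conditions: BnBr (2.1 equiv), K2CO3 (2.2 equiv), DMF, 0 °C to rt
Reagents that add atoms: benzyl bromide, BrCc1ccccc1
Why: Williamson etherification under substrate control: the para hydroxyl (C4) is the most acidic and not hydrogen-bonded, the C6-OH comes next, and the C2-OH, pressed by the C3-methyl into the hydrogen bond with the formyl oxygen and flanked on both sides, should be the last to react.

Step 3
Reactants: 4 4,6-bis(benzyloxy)-2-hydroxy-3-methylbenzaldehyde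
Product: 5 4,6-bis(benzyloxy)-2-methoxy-3-methylbenzaldehyde
Conditions: MeI (3 equiv), K2CO3 (2 equiv), DMF, 50 °C
Reagents that add atoms: iodomethane, CI
Why: Williamson methylation of the remaining chelated, hindered phenol, which needs only excess MeI and warming; nothing else in 4 can be alkylated.

Step 4
Reactants: 6 1-(2,6-dihydroxy-4-methoxyphenyl)ethan-1-one; 7 3-chloro-1-phenylpropan-1-one
Product: 9 3-(3-acetyl-2,4-dihydroxy-6-methoxyphenyl)-1-phenylpropan-1-one, via phenyl vinyl ketone 8 (not isolated)
Conditions: K2CO3 (2.5 equiv), H2O/1,4-dioxane (3:1), 40 °C; 7 (1 equiv) added slowly to 6 (1.5 equiv)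
Reagents that add atoms: none
Why: E1cB loss of HCl from 7 gives enone 8, and the phenoxide of 6 adds through a ring carbon (Michael addition; C-alkylation of an ambident acylphloroglucinol anion is favoured in water, and O-adducts revert by retro-oxa-Michael reaction). The mirror symmetry of 6 makes its two ring CH positions equivalent, so only one mono-adduct is possible; excess 6 and slow addition should hold back a second alkylation.

Step 5
Reactants: 9 3-(3-acetyl-2,4-dihydroxy-6-methoxyphenyl)-1-phenylpropan-1-one
Product: 10 1-{2,6-dihydroxy-3-[(3R)-3-hydroxy-3-phenylpropyl]-4-methoxyphenyl}ethan-1-one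
Conditions: RuCl[(R,R)-TsDPEN](p-cymene) (1 mol %), HCO2H/Et3N (5:2), DMF, 40 °C
Reagents that add atoms: none
Why: Noyori asymmetric transfer hydrogenation of an aryl alkyl ketone; the (R,R) ligand delivers hydride to the face that gives the (R)-carbinol, as with acetophenone and propiophenone. The acetyl carbonyl, hydrogen-bonded to an ortho hydroxyl and flanked by two ortho substituents, should not be reduced.

Step 6
Reactants: 10 1-{2,6-dihydroxy-3-[(3R)-3-hydroxy-3-phenylpropyl]-4-methoxyphenyl}ethan-1-one
Product: 11 1-[(2S)-7-hydroxy-5-methoxy-2-phenyl-3,4-dihydro-2H-chromen-8-yl]ethan-1-one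
Conditions: PPh3 (1.5 equiv), DIAD (1.5 equiv), THF (0.02 M), 0 °C to rt
Reagents that add atoms: none
Why: Intramolecular Mitsunobu etherification: the oxyphosphonium of the (R)-carbinol is displaced by the neighbouring phenoxide in an SN2 step (6-exo-tet) with inversion, which sets C2 as S. The second phenol cannot reach the carbinol carbon, so the position of the chain decides which hydroxyl becomes O1.

Step 7
Reactants: 11 1-[(2S)-7-hydroxy-5-methoxy-2-phenyl-3,4-dihydro-2H-chromen-8-yl]ethan-1-one; 5 4,6-bis(benzyloxy)-2-methoxy-3-methylbenzaldehyde
Product: 12 (2E)-3-[4,6-bis(benzyloxy)-2-methoxy-3-methylphenyl]-1-[(2S)-7-hydroxy-5-methoxy-2-phenyl-3,4-dihydro-2H-chromen-8-yl]prop-2-en-1-one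
Conditions: KOH (50% aq., excess), EtOH, rt to 40 °C, N2
Reagents that add atoms: none
Why: Claisen–Schmidt aldol condensation; 5 cannot enolise, E1cB dehydration gives the conjugated (E)-enone, and in strong base the 7-phenoxide holds the open chalcone against ring closure to the flavanone.

Step 8
Reactants: 12 (2E)-3-[4,6-bis(benzyloxy)-2-methoxy-3-methylphenyl]-1-[(2S)-7-hydroxy-5-methoxy-2-phenyl-3,4-dihydro-2H-chromen-8-yl]prop-2-en-1-one
Product: 14 (2S)-9-[4,6-bis(benzyloxy)-2-methoxy-3-methylphenyl]-5-methoxy-2-phenyl-3,4-dihydro-2H,10H-pyrano[2,3-f]chromen-10-one (isoflavone), via dimethyl acetal 13 (not isolated)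
Conditions: Tl(NO3)3·3H2O (1.1 equiv), MeOH/HC(OMe)3 (3:1), rt; then 10% aq. HCl, MeOH, 60 °C
Reagents that add atoms: none
Why: Oxidative 1,2-aryl migration of a chalcone mediated by trivalent thallium, the standard laboratory isoflavone synthesis from 2'-hydroxychalcones and the chemical counterpart of the aryl shift in isoflavonoid biogenesis. Tl(NO3)3 and methanol add across the enone C=C (oxythallation), with methoxide at the benzylic carbon next to ring D and thallium at the carbon alpha to the ketone. Loss of univalent thallium from that carbon is assisted by ring D, which bridges as a phenonium ion and moves to the alpha carbon; the oxocarbenium ion left behind is trapped by methanol to give acetal 13. Acid then ionises the acetal, the chelated 7-OH of ring A attacks the oxocarbenium carbon (6-exo-trig), and loss of methanol closes the pyranone of 14. No stereocenter is formed in 14 (the epimeric centre of 13 becomes sp2), and C2 of ring C is remote and untouched. The step needs aryl migration to win over conjugate closure of the 7-OH to a flavanone or aurone and over attack of the oxidant on the arenes: the three oxygen donors of ring D give it a high migratory aptitude and fix the regiochemistry of oxythallation, its two ortho substituents shield the beta carbon from the phenol, ring D is fully etherified, and the only phenol of ring A is deactivated by its hydrogen bond to the ketone. The migration puts ring D on the alpha carbon through the very ring carbon that carried the formyl group of 5, so the position of the new C–C bond on ring D is fixed.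

Step 9
Reactants: 14 (2S)-9-[4,6-bis(benzyloxy)-2-methoxy-3-methylphenyl]-5-methoxy-2-phenyl-3,4-dihydro-2H,10H-pyrano[2,3-f]chromen-10-one
Product: 15 2-[4,6-bis(benzyloxy)-2-methoxy-3-methylphenyl]-1-[(2S)-7-hydroxy-5-methoxy-2-phenyl-3,4-dihydro-2H-chromen-8-yl]ethan-1-one
Conditions: 10% aq. KOH/EtOH (1:1), reflux, N2; then AcOH to pH 6
Reagents that add atoms: none
Why: Alkaline degradation of an isoflavone to a deoxybenzoin: hydroxide adds to the O–CH= carbon, the pyranone opens by loss of the ring A phenoxide, and retro-Claisen cleavage of the resulting beta-keto aldehyde expels that carbon as formate. The ketone, flanked by two ortho substituents and an ortho phenoxide, should not be attacked, and benzyl ethers and ring C are inert to base.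

Step 10
Reactants: 15 2-[4,6-bis(benzyloxy)-2-methoxy-3-methylphenyl]-1-[(2S)-7-hydroxy-5-methoxy-2-phenyl-3,4-dihydro-2H-chromen-8-yl]ethan-1-one
Product: 17 (2S)-8-(6-hydroxy-4-methoxy-5-methyl-1-benzofuran-2-yl)-5-methoxy-2-phenyl-3,4-dihydro-2H-chromen-7-ol, via triol ketone 16 (not isolated)
Conditions: H2 (1 atm), 10% Pd/C, EtOAc/MeOH, rt; filter; then TsOH·H2O (10 mol %), MeOH, 50 °C
Reagents that add atoms: none
Why: Hydrogenolysis frees both ring D phenols before any furan double bond exists; the C6-OH of the benzyl unit, the only hydroxyl ortho to the CH2, then adds to the ketone (5-exo-trig) and acid-catalysed loss of water aromatises ring E (cyclodehydration of a 2-hydroxybenzyl aryl ketone to a 2-arylbenzofuran). C2 of ring C carries an unactivated phenyl group and should not ionise under these conditions.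

## Compound list

1 | 2-methylbenzene-1,3,5-triol (2-methylphloroglucinol) | Cc1c(O)cc(O)cc1O | starting material
2 | [(2,4,6-trihydroxy-3-methylphenyl)methylidene]dimethylammonium chloride | C[N+](C)=Cc1c(O)cc(O)c(C)c1O.[Cl-] | intermediate (not isolated)
3 | 2,4,6-trihydroxy-3-methylbenzaldehyde | O=Cc1c(O)cc(O)c(C)c1O | intermediate
4 | 4,6-bis(benzyloxy)-2-hydroxy-3-methylbenzaldehyde | O=Cc1c(OCc2ccccc2)cc(OCc2ccccc2)c(C)c1O | intermediate
5 | 4,6-bis(benzyloxy)-2-methoxy-3-methylbenzaldehyde | O=Cc1c(OCc2ccccc2)cc(OCc2ccccc2)c(C)c1OC | intermediate
6 | 1-(2,6-dihydroxy-4-methoxyphenyl)ethan-1-one | CC(=O)c1c(O)cc(OC)cc1O | starting material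
7 | 3-chloro-1-phenylpropan-1-one | O=C(CCCl)c1ccccc1 | starting material
8 | 1-phenylprop-2-en-1-one (phenyl vinyl ketone) | C=CC(=O)c1ccccc1 | intermediate (not isolated)
9 | 3-(3-acetyl-2,4-dihydroxy-6-methoxyphenyl)-1-phenylpropan-1-one | CC(=O)c1c(O)cc(OC)c(CCC(=O)c2ccccc2)c1O | intermediate
10 | 1-{2,6-dihydroxy-3-[(3R)-3-hydroxy-3-phenylpropyl]-4-methoxyphenyl}ethan-1-one | CC(=O)c1c(O)cc(OC)c(CC[C@@H](O)c2ccccc2)c1O | intermediate
11 | 1-[(2S)-7-hydroxy-5-methoxy-2-phenyl-3,4-dihydro-2H-chromen-8-yl]ethan-1-one | COc1cc(O)c(C(C)=O)c2c1CC[C@@H](c1ccccc1)O2 | intermediate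
12 | (2E)-3-[4,6-bis(benzyloxy)-2-methoxy-3-methylphenyl]-1-[(2S)-7-hydroxy-5-methoxy-2-phenyl-3,4-dihydro-2H-chromen-8-yl]prop-2-en-1-one | COc1cc(O)c(C(=O)/C=C/c3c(OC)c(C)c(OCc4ccccc4)cc3OCc3ccccc3)c2c1CC[C@@H](c1ccccc1)O2 | intermediate
13 | 2-[4,6-bis(benzyloxy)-2-methoxy-3-methylphenyl]-1-[(2S)-7-hydroxy-5-methoxy-2-phenyl-3,4-dihydro-2H-chromen-8-yl]-3,3-dimethoxypropan-1-one (both epimers at the chain C2) | COc1cc(O)c(C(=O)C(C(OC)OC)c3c(OC)c(C)c(OCc4ccccc4)cc3OCc3ccccc3)c2c1CC[C@@H](c1ccccc1)O2 | intermediate (not isolated)
14 | (2S)-9-[4,6-bis(benzyloxy)-2-methoxy-3-methylphenyl]-5-methoxy-2-phenyl-3,4-dihydro-2H,10H-pyrano[2,3-f]chromen-10-one | COc1cc2occ(-c3c(OC)c(C)c(OCc4ccccc4)cc3OCc3ccccc3)c(=O)c2c2c1CC[C@@H](c1ccccc1)O2 | intermediate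
15 | 2-[4,6-bis(benzyloxy)-2-methoxy-3-methylphenyl]-1-[(2S)-7-hydroxy-5-methoxy-2-phenyl-3,4-dihydro-2H-chromen-8-yl]ethan-1-one | COc1cc(O)c(C(=O)Cc3c(OC)c(C)c(OCc4ccccc4)cc3OCc3ccccc3)c2c1CC[C@@H](c1ccccc1)O2 | intermediate
16 | 2-(4,6-dihydroxy-2-methoxy-3-methylphenyl)-1-[(2S)-7-hydroxy-5-methoxy-2-phenyl-3,4-dihydro-2H-chromen-8-yl]ethan-1-one | COc1cc(O)c(C(=O)Cc3c(OC)c(C)c(O)cc3O)c2c1CC[C@@H](c1ccccc1)O2 | intermediate (not isolated)
17 | (2S)-8-(6-hydroxy-4-methoxy-5-methyl-1-benzofuran-2-yl)-5-methoxy-2-phenyl-3,4-dihydro-2H-chromen-7-ol | COc1cc(O)c(-c2cc3c(OC)c(C)c(O)cc3o2)c2c1CC[C@@H](c1ccccc1)O2 | target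

## Step count and risks

Total: 10 steps. Longest linear sequence: 7 steps (4, 5, 6, 7, 8, 9, 10; the ring D branch 1, 2, 3, 7, 8, 9, 10 is equally long).

**Step 8 (key step).** The most likely failure is diversion of the oxidation: attack of trivalent thallium on the one free CH of ring D or on ring A, or conjugate closure of the 7-OH (aurone or flavone formation) outrunning aryl migration. Fallback, setting out from 12:
- Benzylation of the 7-OH (BnBr, K2CO3, DMF) gives the tri-O-benzyl chalcone F1. The phenol must be capped, because alkaline peroxide would otherwise trigger the Algar–Flynn–Oyamada reaction.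
- Nucleophilic epoxidation (H2O2, NaOH, MeOH/THF) gives the trans-epoxide F2.
- BF3·OEt2 (CH2Cl2, 0 °C) opens the epoxide at the benzylic carbon and the aroyl group shifts (Meinwald-type rearrangement), giving the 2-formyl ketone F3, which has the same 1,2-diaryl-C3 skeleton as 13.
- NaOH (aq. EtOH, rt) removes the formyl group by retro-Claisen cleavage to give the tri-O-benzyl deoxybenzoin F4.
- Hydrogenolysis under the conditions of step 10 removes the three benzyl groups and rejoins the route at 16, which closes to 17.

**Step 4.** The most likely failure is O-alkylation instead of C-alkylation, together with a second alkylation at the other ring position and polymerisation of 8. Fallback, setting out from 6: aminomethylation (aq. CH2O, Me2NH, EtOH) gives the Mannich base F5. Heating F5 with trimethyl[(1-phenylethenyl)oxy]silane in toluene at 110 °C expels dimethylamine to an ortho-quinone methide, which is trapped in an inverse-demand hetero-Diels–Alder reaction as the 2-phenyl-2-(trimethylsilyloxy)chroman F6. Aqueous HCl/THF hydrolyses the ketal and rejoins the route at 9. The C–C bond is then made by cycloaddition, and O-alkylation is not possible.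

**Step 6.** The most likely failure is ionisation of the activated benzylic carbinol, with erosion of enantiomeric purity, and elimination to the styrene. Fallback, setting out from 9: acid-catalysed cyclodehydration (TsOH, toluene, reflux, removal of water) gives the 2-phenyl-4H-chromene F7. Asymmetric hydrogenation of its enol ether C=C with a cationic univalent-iridium phosphinooxazoline complex, [Ir(cod)(L*)][B(C6H3(CF3)2)4], under H2 sets C2 directly, the ligand enantiomer being chosen for (2S), and rejoins the route at 11. Steps 5 and 6 are bypassed and no C–O bond is formed at the stereocenter.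

**Step 10.** The most likely failure is over-reduction of the aryl ketone, which would shut off furan closure, or hydrogenolysis of the benzylic O1–C2 bond on long exposure. Fallback, setting out from 14: hydrogenolysis (H2, Pd/C, EtOAc/MeOH) at the isoflavone stage, where the only carbonyl is a vinylogous ester, gives the 2',4'-dihydroxyisoflavone F8. KOH (aq. EtOH, reflux, N2) then excises the O–CH= carbon, and acidification (HCl, 50 °C) closes ring E in the same flask, passing through 16 to 17.

**Step 2.** The most likely failure is poor discrimination between the two ortho hydroxyls, giving the isomeric dibenzyl ether. Fallback, setting out from 1: exhaustive benzylation (BnBr, K2CO3, DMF) gives the tris(benzyl) ether F9, and Vilsmeier–Haack formylation gives the tris(benzyloxy) aldehyde F10 as the only possible isomer. BCl3 (1 equiv, CH2Cl2, −78 °C) cleaves only an ether ortho to the formyl group through a six-membered boron chelate. Of the two such ethers, the one flanked by the methyl group is twisted out of conjugation and more basic, and should go first, which rejoins the route at 4. The selection then rests on chelation-assisted dealkylation and no longer on relative rates of alkylation.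

## Further compounds

F1 | step 8 | (2E)-3-[4,6-bis(benzyloxy)-2-methoxy-3-methylphenyl]-1-[(2S)-7-(benzyloxy)-5-methoxy-2-phenyl-3,4-dihydro-2H-chromen-8-yl]prop-2-en-1-one | COc1cc(OCc5ccccc5)c(C(=O)/C=C/c3c(OC)c(C)c(OCc4ccccc4)cc3OCc3ccccc3)c2c1CC[C@@H](c1ccccc1)O2
F2 | step 8 | [(2S)-7-(benzyloxy)-5-methoxy-2-phenyl-3,4-dihydro-2H-chromen-8-yl]{3-[4,6-bis(benzyloxy)-2-methoxy-3-methylphenyl]oxiran-2-yl}methanone (trans-epoxide, both diastereomers) | COc1cc(OCc5ccccc5)c(C(=O)C6OC6c3c(OC)c(C)c(OCc4ccccc4)cc3OCc3ccccc3)c2c1CC[C@@H](c1ccccc1)O2
F3 | step 8 | 2-[4,6-bis(benzyloxy)-2-methoxy-3-methylphenyl]-3-[(2S)-7-(benzyloxy)-5-methoxy-2-phenyl-3,4-dihydro-2H-chromen-8-yl]-3-oxopropanal (both epimers) | COc1cc(OCc5ccccc5)c(C(=O)C(C=O)c3c(OC)c(C)c(OCc4ccccc4)cc3OCc3ccccc3)c2c1CC[C@@H](c1ccccc1)O2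
F4 | step 8 | 2-[4,6-bis(benzyloxy)-2-methoxy-3-methylphenyl]-1-[(2S)-7-(benzyloxy)-5-methoxy-2-phenyl-3,4-dihydro-2H-chromen-8-yl]ethan-1-one | COc1cc(OCc5ccccc5)c(C(=O)Cc3c(OC)c(C)c(OCc4ccccc4)cc3OCc3ccccc3)c2c1CC[C@@H](c1ccccc1)O2
F5 | step 4 | 1-{3-[(dimethylamino)methyl]-2,6-dihydroxy-4-methoxyphenyl}ethan-1-one | CC(=O)c1c(O)cc(OC)c(CN(C)C)c1O
F6 | step 4 | 1-[7-hydroxy-5-methoxy-2-phenyl-2-(trimethylsilyloxy)-3,4-dihydro-2H-chromen-8-yl]ethan-1-one (racemic) | COc1cc(O)c(C(C)=O)c2c1CCC(O[Si](C)(C)C)(c1ccccc1)O2
F7 | step 6 | 1-(7-hydroxy-5-methoxy-2-phenyl-4H-chromen-8-yl)ethan-1-one | COc1cc(O)c(C(C)=O)c2c1CC=C(c1ccccc1)O2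
F8 | step 10 | (2S)-9-(4,6-dihydroxy-2-methoxy-3-methylphenyl)-5-methoxy-2-phenyl-3,4-dihydro-2H,10H-pyrano[2,3-f]chromen-10-one | COc1cc2occ(-c3c(OC)c(C)c(O)cc3O)c(=O)c2c2c1CC[C@@H](c1ccccc1)O2
F9 | step 2 | 1,3,5-tris(benzyloxy)-2-methylbenzene | Cc1c(OCc2ccccc2)cc(OCc2ccccc2)cc1OCc1ccccc1
F10 | step 2 | 2,4,6-tris(benzyloxy)-3-methylbenzaldehyde | O=Cc1c(OCc2ccccc2)cc(OCc2ccccc2)c(C)c1OCc1ccccc1
A1 | alternative 1 | (2S)-7-(benzyloxy)-8-bromo-5-methoxy-2-phenyl-3,4-dihydro-2H-chromene | COc1cc(OCc3ccccc3)c(Br)c2c1CC[C@@H](c1ccccc1)O2
A2 | alternative 1 | 2-[6-(benzyloxy)-4-methoxy-5-methyl-1-benzofuran-2-yl]-4,4,5,5-tetramethyl-1,3,2-dioxaborolane | COc1c(C)c(OCc2ccccc2)cc2oc(B3OC(C)(C)C(C)(C)O3)cc12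
A3 | alternative 2 | (2S)-7-(benzyloxy)-5-methoxy-2-phenyl-3,4-dihydro-2H-chromene-8-carboxylic acid | COc1cc(OCc3ccccc3)c(C(=O)O)c2c1CC[C@@H](c1ccccc1)O2
A4 | alternative 2 | {[4-(benzyloxy)-6-hydroxy-2-methoxy-3-methylphenyl]methyl}triphenylphosphonium bromide | COc1c(C)c(OCc2ccccc2)cc(O)c1C[P+](c1ccccc1)(c1ccccc1)c1ccccc1.[Br-]
A5 | alternative 3 | 1,5-bis(benzyloxy)-2-bromo-3-methoxy-4-methylbenzene | COc1c(C)c(OCc2ccccc2)cc(OCc2ccccc2)c1Br
A6 | alternative 3 | 1-[(2S)-5-methoxy-7-(methoxymethoxy)-2-phenyl-3,4-dihydro-2H-chromen-8-yl]ethan-1-one | COc1cc(OCOC)c(C(C)=O)c2c1CC[C@@H](c1ccccc1)O2
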